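**Retrosynthetic overview**
- The target, (4R)-4-[(2R)-1-(4-hydroxy-3-methoxyphenyl)propan-2-yl]-4,5-dimethoxy-2-(prop-2-en-1-yl)cyclohexa-2,5-dien-1-one, comes from an isomeric 2,4-dienone by O-methylation of its ketone oxygen, hydrolysis at the other alkoxy carbon (1,3-carbonyl transposition) and desilylation.
- That dienone comes from an o-quinol silyl ether by an α-ketol 1,2-shift of the (R)-1-arylpropan-2-yl group from the carbinol carbon to the neighbouring carbonyl carbon; this makes the quaternary C–C bond and relays the stereocentre, and the new alkoxide is methylated.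
- The o-quinol comes from 2,5-dimethoxy-1,4-benzoquinone by two successive carbonyl additions (ligand-controlled secondary alkyl-lithium, then allylmagnesium bromide) and vinylogous hydrolysis.
- The alkyl-lithium comes from the (R)-iodide, made with inversion from the (S)-alcohol, which comes from (S)-propylene oxide and an aryl Grignard reagent built from catechol.
- No ring is formed: the dienone ring is bought as 1,4-benzoquinone and the arene as catechol.

The enantiomer of the bis(oxazoline) is chosen by screening so that it is the matched ligand for the (R)-alkyl-lithium.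

Step 1
Reactants: 1 benzene-1,2-diol (catechol)
Product: 2 2-methoxyphenol
Conditions: MeI (1.0 equiv), K2CO3, acetone, reflux
Reagents that add atoms: iodomethane (IC)
Why: Williamson ether synthesis with one equivalent of MeI methylates one of the two equivalent phenols, unreacted catechol and 1,2-dimethoxybenzene being removed by extraction and distillation; no stereocentre is involved.

Step 2
Reactants: 2 2-methoxyphenol
Product: 3 4-bromo-2-methoxyphenol
Conditions: NBS, MeCN, 0 °C
Reagents that add atoms: N-bromosuccinimide (O=C1CCC(=O)N1Br)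
Why: Electrophilic aromatic bromination goes para to the free hydroxyl group, the strongest donor on the ring; no stereocentre is involved.

Step 3
Reactants: 3 4-bromo-2-methoxyphenol
Product: 4 (4-bromo-2-methoxyphenoxy)tri(propan-2-yl)silane
Conditions: i-Pr3SiCl, imidazole, DMF, rt
Reagents that add atoms: chlorotri(propan-2-yl)silane (CC(C)[Si](Cl)(C(C)C)C(C)C)
Why: Silyl ether formation gives a bulky aryl silyl ether that withstands Grignard and organolithium reagents, alkoxide base and methylating agents and is removed by fluoride at the end; no stereocentre is involved.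

Step 4
Reactants: 4 (4-bromo-2-methoxyphenoxy)tri(propan-2-yl)silane; 5 (2S)-2-methyloxirane
Product: 7 (2S)-1-{3-methoxy-4-[tri(propan-2-yl)silyloxy]phenyl}propan-2-ol, via aryl Grignard reagent 6 (not isolated)
Conditions: Mg, THF, rt; CuI (10 mol%), 5, −30 → 0 °C; H2O
Reagents that add atoms: none
Why: Copper-catalysed SN2 opening of the epoxide by the aryl Grignard reagent takes place at the unsubstituted carbon, so the stereocentre of 5 is carried over untouched and the alcohol is (S).

Step 5
Reactants: 7 (2S)-1-{3-methoxy-4-[tri(propan-2-yl)silyloxy]phenyl}propan-2-ol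
Product: 8 {4-[(2R)-2-iodopropyl]-2-methoxyphenoxy}tri(propan-2-yl)silane
Conditions: PPh3, I2, imidazole, CH2Cl2, −10 °C
Reagents that add atoms: iodine ([I][I])
Why: Appel reaction, in which iodide displaces the alkoxyphosphonium group by SN2 with inversion, so the (S)-alcohol gives the (R)-iodide; low temperature and short time limit iodide exchange.

Step 6
Reactants: 9 cyclohexa-2,5-diene-1,4-dione (1,4-benzoquinone)
Product: 10 2,5-dimethoxycyclohexa-2,5-diene-1,4-dione
Conditions: MeOH, ZnCl2, reflux (3 equiv of 9 per 10)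
Reagents that add atoms: methanol (CO)
Why: Lewis-acid-promoted conjugate addition of methanol to the quinone followed by re-oxidation of the methoxyhydroquinone by excess quinone, run twice, gives the sparingly soluble 2,5-dimethoxyquinone (oxidative nucleophilic addition to a quinone); no stereocentre is involved.

Step 7
Reactants: 8 {4-[(2R)-2-iodopropyl]-2-methoxyphenoxy}tri(propan-2-yl)silane; 10 2,5-dimethoxycyclohexa-2,5-diene-1,4-dione; 11 allylmagnesium bromide
Product: 16 (6S)-4-methoxy-6-[(2R)-1-{3-methoxy-4-[tri(propan-2-yl)silyloxy]phenyl}propan-2-yl]-3-(prop-2-en-1-yl)-6-(trimethylsilyloxy)cyclohexa-2,4-dien-1-one, via alkyl-lithium 12 (not isolated), via lithium quinolate 13 (not isolated), via quinol silyl ether 14 (not isolated), via allyl carbinol 15 (not isolated)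
Conditions: t-BuLi (2.05 equiv), pentane–Et2O 3:2, −100 °C, 1 min; chiral 2,2-bis(4-tert-butyl-4,5-dihydro-1,3-oxazol-2-yl)propane (1.2 equiv, the enantiomer that gives the drawn configuration of 13), toluene, −100 °C; cannulate into 10, THF–toluene, −90 °C; Me3SiCl, −78 °C; 11, −78 → −40 °C; AcOH–NaOAc buffer (pH 5), 0 °C
Reagents that add atoms: chlorotrimethylsilane (C[Si](C)(C)Cl); water (O)
Why: Proposed new method: iodine–lithium exchange at −100 °C is retentive and the secondary alkyl-lithium holds its configuration long enough to be trapped, and here it is delivered as its complex with a C2-symmetric bis(oxazoline) to one enantiotopic face of a carbonyl group of the flat quinone 10, which holds lithium between the C=O and the neighbouring methoxy oxygen, so that ligand and chiral alkyl group act as a matched pair and set the quinol carbon of 13 as (S) with retention at the side-chain carbon; the alkoxide is capped as its silyl ether so that, after 1,2-addition of 11 to the remaining carbonyl, only the free allyl carbinol of 15 ionises in the buffer and water enters at the methoxy-bearing enol-ether carbon faster than any cationic shift (Stork–Danheiser vinylogous hydrolysis) to give 16; the closest known reaction types are bis(oxazoline)- or sparteine-mediated enantioselective additions of organolithiums to C=N bonds and ligand-free 1,2-additions of organolithiums to dialkoxyquinones.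

Step 8
Reactants: 16 (6S)-4-methoxy-6-[(2R)-1-{3-methoxy-4-[tri(propan-2-yl)silyloxy]phenyl}propan-2-yl]-3-(prop-2-en-1-yl)-6-(trimethylsilyloxy)cyclohexa-2,4-dien-1-one
Product: 19 (6R)-3,6-dimethoxy-6-[(2R)-1-{3-methoxy-4-[tri(propan-2-yl)silyloxy]phenyl}propan-2-yl]-4-(prop-2-en-1-yl)cyclohexa-2,4-dien-1-one, via potassium alkoxide 17 (not isolated), via rearranged alkoxide 18 (not isolated)
Conditions: KOt-Bu (1.1 equiv), THF, −78 → 0 °C; MeI, DMPU, 0 °C
Reagents that add atoms: iodomethane (IC)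
Why: tert-Butoxide takes off the trimethylsilyl group and the o-quinol alkoxide 17 undergoes an α-ketol (acyloin) rearrangement in which the secondary alkyl group shifts suprafacially, with retention at its own carbon, from C-6 to the carbonyl carbon; the equilibrium lies on the side of 18 because its new ketone is a vinylogous ester, the group stays on the ring face it occupied so the new quaternary carbon is (R), and Williamson methylation of the tertiary alkoxide fixes it.

Step 9
Reactants: 19 (6R)-3,6-dimethoxy-6-[(2R)-1-{3-methoxy-4-[tri(propan-2-yl)silyloxy]phenyl}propan-2-yl]-4-(prop-2-en-1-yl)cyclohexa-2,4-dien-1-one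
Product: 22 (4R)-4-[(2R)-1-(4-hydroxy-3-methoxyphenyl)propan-2-yl]-4,5-dimethoxy-2-(prop-2-en-1-yl)cyclohexa-2,5-dien-1-one, via oxocarbenium salt 20 (not isolated), via silyl-protected dienone 21 (not isolated)
Conditions: Me3OBF4, CH2Cl2, −20 → 0 °C; sat. aq. NaHCO3, THF, 0 °C; Bu4NF, AcOH, THF, 0 °C
Reagents that add atoms: trimethyloxonium tetrafluoroborate (C[O+](C)C.F[B-](F)(F)F); water (O)
Why: Meerwein O-methylation of the vinylogous-ester carbonyl gives the 1,3-dimethoxy-substituted cation 20, water attacks its less hindered alkoxy carbon (flanked by two sp2 carbons, not the one next to the quaternary centre) and the hemiketal loses methanol, which moves the carbonyl (1,3-carbonyl transposition of a vinylogous ester) without touching a stereocentre, and fluoride then cleaves the aryl silyl ether.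

**Compound list**
1 | benzene-1,2-diol (catechol) | Oc1ccccc1O | starting material
2 | 2-methoxyphenol | COc1ccccc1O | intermediate
3 | 4-bromo-2-methoxyphenol | COc1cc(Br)ccc1O | intermediate
4 | (4-bromo-2-methoxyphenoxy)tri(propan-2-yl)silane | COc1cc(Br)ccc1O[Si](C(C)C)(C(C)C)C(C)C | intermediate
5 | (2S)-2-methyloxirane | C[C@H]1CO1 | starting material
6 | bromo{3-methoxy-4-[tri(propan-2-yl)silyloxy]phenyl}magnesium | COc1cc([Mg]Br)ccc1O[Si](C(C)C)(C(C)C)C(C)C | intermediate
7 | (2S)-1-{3-methoxy-4-[tri(propan-2-yl)silyloxy]phenyl}propan-2-ol | C[C@H](O)Cc1ccc(O[Si](C(C)C)(C(C)C)C(C)C)c(OC)c1 | intermediate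
8 | {4-[(2R)-2-iodopropyl]-2-methoxyphenoxy}tri(propan-2-yl)silane | I[C@H](C)Cc1ccc(O[Si](C(C)C)(C(C)C)C(C)C)c(OC)c1 | intermediate
9 | cyclohexa-2,5-diene-1,4-dione (1,4-benzoquinone) | O=C1C=CC(=O)C=C1 | starting material
10 | 2,5-dimethoxycyclohexa-2,5-diene-1,4-dione | COC1=CC(=O)C(OC)=CC1=O | intermediate
11 | allylmagnesium bromide | C=CC[Mg]Br | starting material
12 | [(2R)-1-{3-methoxy-4-[tri(propan-2-yl)silyloxy]phenyl}propan-2-yl]lithium | C[C@@H]([Li])Cc1ccc(O[Si](C(C)C)(C(C)C)C(C)C)c(OC)c1 | intermediate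
13 | lithium (1S)-2,5-dimethoxy-1-[(2R)-1-{3-methoxy-4-[tri(propan-2-yl)silyloxy]phenyl}propan-2-yl]-4-oxocyclohexa-2,5-dien-1-olate | COC1=CC(=O)C(OC)=C[C@@]1([O-])[C@H](C)Cc1ccc(O[Si](C(C)C)(C(C)C)C(C)C)c(OC)c1.[Li+] | intermediate
14 | (4S)-2,5-dimethoxy-4-[(2R)-1-{3-methoxy-4-[tri(propan-2-yl)silyloxy]phenyl}propan-2-yl]-4-(trimethylsilyloxy)cyclohexa-2,5-dien-1-one | COC1=CC(=O)C(OC)=C[C@@]1(O[Si](C)(C)C)[C@H](C)Cc1ccc(O[Si](C(C)C)(C(C)C)C(C)C)c(OC)c1 | intermediate
15 | (4S)-2,5-dimethoxy-4-[(2R)-1-{3-methoxy-4-[tri(propan-2-yl)silyloxy]phenyl}propan-2-yl]-1-(prop-2-en-1-yl)-4-(trimethylsilyloxy)cyclohexa-2,5-dien-1-ol (both C-1 epimers) | COC1=CC(O)(CC=C)C(OC)=C[C@@]1(O[Si](C)(C)C)[C@H](C)Cc1ccc(O[Si](C(C)C)(C(C)C)C(C)C)c(OC)c1 | intermediate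
16 | (6S)-4-methoxy-6-[(2R)-1-{3-methoxy-4-[tri(propan-2-yl)silyloxy]phenyl}propan-2-yl]-3-(prop-2-en-1-yl)-6-(trimethylsilyloxy)cyclohexa-2,4-dien-1-one | C=CCC1=CC(=O)[C@](O[Si](C)(C)C)([C@H](C)Cc2ccc(O[Si](C(C)C)(C(C)C)C(C)C)c(OC)c2)C=C1OC | intermediate
17 | potassium (1S)-3-methoxy-1-[(2R)-1-{3-methoxy-4-[tri(propan-2-yl)silyloxy]phenyl}propan-2-yl]-6-oxo-4-(prop-2-en-1-yl)cyclohexa-2,4-dien-1-olate | C=CCC1=CC(=O)[C@]([O-])([C@H](C)Cc2ccc(O[Si](C(C)C)(C(C)C)C(C)C)c(OC)c2)C=C1OC.[K+] | intermediate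
18 | potassium (1R)-4-methoxy-1-[(2R)-1-{3-methoxy-4-[tri(propan-2-yl)silyloxy]phenyl}propan-2-yl]-6-oxo-3-(prop-2-en-1-yl)cyclohexa-2,4-dien-1-olate | C=CCC1=C[C@]([O-])([C@H](C)Cc2ccc(O[Si](C(C)C)(C(C)C)C(C)C)c(OC)c2)C(=O)C=C1OC.[K+] | intermediate
19 | (6R)-3,6-dimethoxy-6-[(2R)-1-{3-methoxy-4-[tri(propan-2-yl)silyloxy]phenyl}propan-2-yl]-4-(prop-2-en-1-yl)cyclohexa-2,4-dien-1-one | C=CCC1=C[C@](OC)([C@H](C)Cc2ccc(O[Si](C(C)C)(C(C)C)C(C)C)c(OC)c2)C(=O)C=C1OC | intermediate
20 | {(4R)-4,5-dimethoxy-4-[(2R)-1-{3-methoxy-4-[tri(propan-2-yl)silyloxy]phenyl}propan-2-yl]-2-(prop-2-en-1-yl)cyclohexa-2,5-dien-1-ylidene}(methyl)oxonium tetrafluoroborate | C=CCC1=C[C@](OC)([C@H](C)Cc2ccc(O[Si](C(C)C)(C(C)C)C(C)C)c(OC)c2)C(OC)=CC1=[O+]C.F[B-](F)(F)F | intermediate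
21 | (4R)-4,5-dimethoxy-4-[(2R)-1-{3-methoxy-4-[tri(propan-2-yl)silyloxy]phenyl}propan-2-yl]-2-(prop-2-en-1-yl)cyclohexa-2,5-dien-1-one | C=CCC1=C[C@](OC)([C@H](C)Cc2ccc(O[Si](C(C)C)(C(C)C)C(C)C)c(OC)c2)C(OC)=CC1=O | intermediate
22 | (4R)-4-[(2R)-1-(4-hydroxy-3-methoxyphenyl)propan-2-yl]-4,5-dimethoxy-2-(prop-2-en-1-yl)cyclohexa-2,5-dien-1-one | C=CCC1=C[C@](OC)([C@H](C)Cc2ccc(O)c(OC)c2)C(OC)=CC1=O | target

**Step count**
Total step count: 9. Longest linear sequence: 8 (steps 1, 2, 3, 4, 5, 7, 8, 9); step 6 is a one-step branch.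

**Steps most likely to fail, with fallbacks**

The first is step 7, the proposed new method. The secondary alkyl-lithium may reduce the quinone by electron transfer, the ligated reagent may epimerise, or the ligand may give little facial control. The fallback uses known chemistry only and sets out from 8 and 10. The ligand is left out and alkyl-lithium 12 adds to 10 as any organolithium adds to a dialkoxyquinone. This gives 13 together with its epimer lithium (1R)-2,5-dimethoxy-1-[(2R)-1-{3-methoxy-4-[tri(propan-2-yl)silyloxy]phenyl}propan-2-yl]-4-oxocyclohexa-2,5-dien-1-olate F1. The same silylation, allyl addition and buffered hydrolysis then give, beside 14, 15 and 16, the epimers (4R)-2,5-dimethoxy-4-[(2R)-1-{3-methoxy-4-[tri(propan-2-yl)silyloxy]phenyl}propan-2-yl]-4-(trimethylsilyloxy)cyclohexa-2,5-dien-1-one F2, (4R)-2,5-dimethoxy-4-[(2R)-1-{3-methoxy-4-[tri(propan-2-yl)silyloxy]phenyl}propan-2-yl]-1-(prop-2-en-1-yl)-4-(trimethylsilyloxy)cyclohexa-2,5-dien-1-ol F3 and (6R)-4-methoxy-6-[(2R)-1-{3-methoxy-4-[tri(propan-2-yl)silyloxy]phenyl}propan-2-yl]-3-(prop-2-en-1-yl)-6-(trimethylsilyloxy)cyclohexa-2,4-dien-1-one F4. Because the side chain is fixed as (R), 16 and F4 are diastereomers; they are separated by chromatography and the route comes back at 16, at the cost of half the material.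

The second is step 8. The ring vinyl carbon may migrate in place of the side chain (ring contraction), which could also scramble the quinol stereocentre, or desilylation by tert-butoxide may be slow. The fallback gives up the shift and puts the side chain directly on the carbon that must carry it; it sets out from 9 and uses 12 made from 8. Quinone 9 is allylated with allyltrimethylsilane and TiCl4 (Hosomi–Sakurai conjugate allylation) to 2-(prop-2-en-1-yl)benzene-1,4-diol F5. This is oxidised with Ag2O to 2-(prop-2-en-1-yl)cyclohexa-2,5-diene-1,4-dione F6 and methoxylated with MeOH and ZnCl2 as in step 6 to 2-methoxy-5-(prop-2-en-1-yl)cyclohexa-2,5-diene-1,4-dione F7. Under the ligand control of step 7 (enantiomer chosen here to deliver F8), alkyl-lithium 12 adds to the more electrophilic carbonyl of F7, the one next to the methoxy-bearing carbon, to give lithium (1R)-2-methoxy-1-[(2R)-1-{3-methoxy-4-[tri(propan-2-yl)silyloxy]phenyl}propan-2-yl]-4-oxo-5-(prop-2-en-1-yl)cyclohexa-2,5-dien-1-olate F8. This is O-methylated in the flask with MeI, and the route comes back at 21, which only needs the fluoride treatment of step 9.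

The third is step 9. Water may attack cation 20 at the carbon next to the quaternary centre and return 19, or the cation may undergo a dienone–phenol type shift before the quench. The fallback sets out from 19. It is saponified with aqueous NaOH in THF at 0 °C to the vinylogous acid (6R)-3-hydroxy-6-methoxy-6-[(2R)-1-{3-methoxy-4-[tri(propan-2-yl)silyloxy]phenyl}propan-2-yl]-4-(prop-2-en-1-yl)cyclohexa-2,4-dien-1-one F9. This is re-methylated with trimethylsilyldiazomethane in MeOH, which gives both enol ethers, 21 and 19. They are separated, 19 is recycled, and the route comes back at 21.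

**Further compounds**
F1 | step 7 | lithium (1R)-2,5-dimethoxy-1-[(2R)-1-{3-methoxy-4-[tri(propan-2-yl)silyloxy]phenyl}propan-2-yl]-4-oxocyclohexa-2,5-dien-1-olate | COC1=CC(=O)C(OC)=C[C@]1([O-])[C@H](C)Cc1ccc(O[Si](C(C)C)(C(C)C)C(C)C)c(OC)c1.[Li+]
F2 | step 7 | (4R)-2,5-dimethoxy-4-[(2R)-1-{3-methoxy-4-[tri(propan-2-yl)silyloxy]phenyl}propan-2-yl]-4-(trimethylsilyloxy)cyclohexa-2,5-dien-1-one | COC1=CC(=O)C(OC)=C[C@]1(O[Si](C)(C)C)[C@H](C)Cc1ccc(O[Si](C(C)C)(C(C)C)C(C)C)c(OC)c1
F3 | step 7 | (4R)-2,5-dimethoxy-4-[(2R)-1-{3-methoxy-4-[tri(propan-2-yl)silyloxy]phenyl}propan-2-yl]-1-(prop-2-en-1-yl)-4-(trimethylsilyloxy)cyclohexa-2,5-dien-1-ol | COC1=CC(O)(CC=C)C(OC)=C[C@]1(O[Si](C)(C)C)[C@H](C)Cc1ccc(O[Si](C(C)C)(C(C)C)C(C)C)c(OC)c1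
F4 | step 7 | (6R)-4-methoxy-6-[(2R)-1-{3-methoxy-4-[tri(propan-2-yl)silyloxy]phenyl}propan-2-yl]-3-(prop-2-en-1-yl)-6-(trimethylsilyloxy)cyclohexa-2,4-dien-1-one | C=CCC1=CC(=O)[C@@](O[Si](C)(C)C)([C@H](C)Cc2ccc(O[Si](C(C)C)(C(C)C)C(C)C)c(OC)c2)C=C1OC
F5 | step 8 | 2-(prop-2-en-1-yl)benzene-1,4-diol | C=CCc1cc(O)ccc1O
F6 | step 8 | 2-(prop-2-en-1-yl)cyclohexa-2,5-diene-1,4-dione | C=CCC1=CC(=O)C=CC1=O
F7 | step 8 | 2-methoxy-5-(prop-2-en-1-yl)cyclohexa-2,5-diene-1,4-dione | C=CCC1=CC(=O)C(OC)=CC1=O
F8 | step 8 | lithium (1R)-2-methoxy-1-[(2R)-1-{3-methoxy-4-[tri(propan-2-yl)silyloxy]phenyl}propan-2-yl]-4-oxo-5-(prop-2-en-1-yl)cyclohexa-2,5-dien-1-olate | C=CCC1=C[C@]([O-])([C@H](C)Cc2ccc(O[Si](C(C)C)(C(C)C)C(C)C)c(OC)c2)C(OC)=CC1=O.[Li+]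
F9 | step 9 | (6R)-3-hydroxy-6-methoxy-6-[(2R)-1-{3-methoxy-4-[tri(propan-2-yl)silyloxy]phenyl}propan-2-yl]-4-(prop-2-en-1-yl)cyclohexa-2,4-dien-1-one | C=CCC1=C[C@](OC)([C@H](C)Cc2ccc(O[Si](C(C)C)(C(C)C)C(C)C)c(OC)c2)C(=O)C=C1O
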